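**Assumption:** Rigidin C has no stereocentres (it is achiral), so "single enantiomer" sets no stereochemical task; the route delivers the one constitutional structure given.

## Retrosynthetic overview

- Final step: cleave two O-benzyl groups, the only protecting groups, from the bis-benzyl ether of rigidin C.
- Ring B (pyrimidine-2,4-dione) is formed last: C2 carbonyl insertion between the 2-NH2 and 3-CONH2 groups of a pyrrole, using oxalyl chloride.
- Ring A (pyrrole) is formed first, in one pot from three components: an N-mesyl aminoketone, O-benzylvanillin and cyanoacetamide. Loss of methanesulfinate aromatises the ring.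
- The N-mesyl aminoketone comes from 4-(benzyloxy)phenacyl bromide and methanesulfonamide.

## Route

**Step 1**
Reactants: 1 2-bromo-1-[4-(benzyloxy)phenyl]ethan-1-one; 2 methanesulfonamide
Product: 3 N-{2-[4-(benzyloxy)phenyl]-2-oxoethyl}methanesulfonamide
Conditions: MsNH2 (3 equiv), K2CO3 (1.5 equiv), MeCN, rt, 16 h
Reagents that add atoms: none
Why: SN2 N-alkylation of the sulfonamide anion by the reactive phenacyl bromide; excess sulfonamide suppresses double alkylation and the benzyl ether is inert to K2CO3.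

**Step 2**
Reactants: 3 N-{2-[4-(benzyloxy)phenyl]-2-oxoethyl}methanesulfonamide; 4 4-(benzyloxy)-3-methoxybenzaldehyde; 5 2-cyanoacetamide
Product: 9 2-amino-5-[4-(benzyloxy)benzoyl]-4-[4-(benzyloxy)-3-methoxyphenyl]-1H-pyrrole-3-carboxamide, via Knoevenagel cyanoacrylamide 6 (not isolated), via Michael adduct 7 (not isolated), via N-mesyl aminopyrroline 8 (not isolated)
Conditions: K2CO3 (1 equiv), EtOH, reflux, 24 h
Reagents that add atoms: none
Why: A multicomponent domino sequence (Knoevenagel condensation, Michael addition of the activated CH2 of 3, 5-exo-dig addition of the sulfonamide N to the nitrile, then base-induced elimination of methanesulfinate) gives the aromatic 2-aminopyrrole without an external oxidant; the transient sp3 centres are destroyed on aromatisation.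

**Step 3**
Reactants: 9 2-amino-5-[4-(benzyloxy)benzoyl]-4-[4-(benzyloxy)-3-methoxyphenyl]-1H-pyrrole-3-carboxamide
Product: 11 6-[4-(benzyloxy)benzoyl]-5-[4-(benzyloxy)-3-methoxyphenyl]-1H-pyrrolo[2,3-d]pyrimidine-2,4(3H,7H)-dione, via acyl isocyanate 10 (not isolated)
Conditions: (COCl)2 (1.5 equiv), diglyme, 0 °C → 120 °C, 3 h
Reagents that add atoms: oxalyl chloride O=C(Cl)C(Cl)=O
Why: The primary carboxamide and oxalyl chloride give an acyl isocyanate with loss of CO and HCl (Speziale reaction), and the adjacent 2-amino group adds to it in a 6-membered ring closure to form the cyclic acylurea; the benzyl ethers and the deactivated ketone are inert.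

**Step 4**
Reactants: 11 6-[4-(benzyloxy)benzoyl]-5-[4-(benzyloxy)-3-methoxyphenyl]-1H-pyrrolo[2,3-d]pyrimidine-2,4(3H,7H)-dione
Product: 12 rigidin C, 6-(4-hydroxybenzoyl)-5-(4-hydroxy-3-methoxyphenyl)-1H-pyrrolo[2,3-d]pyrimidine-2,4(3H,7H)-dione
Conditions: H2 (1 atm), 10% Pd/C, DMF–MeOH 1:1, rt
Reagents that add atoms: none
Why: Catalytic hydrogenolysis cleaves both aryl benzyl ethers, while the 2-acylpyrrole ketone (a vinylogous amide), the aryl methyl ether and the heteroaromatic core resist reduction at 1 atm.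

## Compound list

1 | 2-bromo-1-[4-(benzyloxy)phenyl]ethan-1-one | O=C(CBr)c1ccc(OCc2ccccc2)cc1 | starting material
2 | methanesulfonamide | CS(N)(=O)=O | starting material
3 | N-{2-[4-(benzyloxy)phenyl]-2-oxoethyl}methanesulfonamide | CS(=O)(=O)NCC(=O)c1ccc(OCc2ccccc2)cc1 | intermediate
4 | 4-(benzyloxy)-3-methoxybenzaldehyde (O-benzylvanillin) | COc1cc(C=O)ccc1OCc1ccccc1 | starting material
5 | 2-cyanoacetamide | N#CCC(N)=O | starting material
6 | (E)-3-[4-(benzyloxy)-3-methoxyphenyl]-2-cyanoprop-2-enamide (Knoevenagel adduct, not isolated) | COc1cc(/C=C(\C#N)C(N)=O)ccc1OCc1ccccc1 | intermediate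
7 | 3-[4-(benzyloxy)-3-methoxyphenyl]-5-[4-(benzyloxy)phenyl]-2-cyano-4-(methanesulfonamido)-5-oxopentanamide (Michael adduct, diastereomer mixture, not isolated) | COc1cc(C(C(C#N)C(N)=O)C(NS(C)(=O)=O)C(=O)c2ccc(OCc3ccccc3)cc2)ccc1OCc1ccccc1 | intermediate
8 | 2-amino-5-[4-(benzyloxy)benzoyl]-4-[4-(benzyloxy)-3-methoxyphenyl]-1-(methanesulfonyl)-4,5-dihydro-1H-pyrrole-3-carboxamide (diastereomer mixture, not isolated) | COc1cc(C2C(C(N)=O)=C(N)N(S(C)(=O)=O)C2C(=O)c2ccc(OCc3ccccc3)cc2)ccc1OCc1ccccc1 | intermediate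
9 | 2-amino-5-[4-(benzyloxy)benzoyl]-4-[4-(benzyloxy)-3-methoxyphenyl]-1H-pyrrole-3-carboxamide | COc1cc(-c2c(C(=O)c3ccc(OCc4ccccc4)cc3)[nH]c(N)c2C(N)=O)ccc1OCc1ccccc1 | intermediate
10 | 2-amino-5-[4-(benzyloxy)benzoyl]-4-[4-(benzyloxy)-3-methoxyphenyl]-1H-pyrrole-3-carbonyl isocyanate (not isolated) | COc1cc(-c2c(C(=O)c3ccc(OCc4ccccc4)cc3)[nH]c(N)c2C(=O)N=C=O)ccc1OCc1ccccc1 | intermediate
11 | 6-[4-(benzyloxy)benzoyl]-5-[4-(benzyloxy)-3-methoxyphenyl]-1H-pyrrolo[2,3-d]pyrimidine-2,4(3H,7H)-dione | COc1cc(-c2c(C(=O)c3ccc(OCc4ccccc4)cc3)[nH]c3[nH]c(=O)[nH]c(=O)c23)ccc1OCc1ccccc1 | intermediate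
12 | rigidin C, 6-(4-hydroxybenzoyl)-5-(4-hydroxy-3-methoxyphenyl)-1H-pyrrolo[2,3-d]pyrimidine-2,4(3H,7H)-dione | COc1cc(-c2c(C(=O)c3ccc(O)cc3)[nH]c3[nH]c(=O)[nH]c(=O)c23)ccc1O | target

## Summary

Total step count: 4. Longest linear sequence: 4 steps (1 → 3 → 9 → 11 → 12).

**Steps most likely to fail, and fallbacks**

Step 2 (three-component pyrrole assembly). The risk is that 3 undergoes aldol or self-condensation with the aldehyde before the slow Knoevenagel/Michael sequence of the weakly electrophilic cyanoacrylamide. The fallback sets out from 4 and 3 and comes back at 9. Aldehyde 4 is first condensed separately with malononitrile (piperidine cat., EtOH, rt) to give crystalline 2-[4-(benzyloxy)-3-methoxybenzylidene]malononitrile F1, a much stronger Michael acceptor. F1 and 3 (K2CO3, EtOH, reflux) then undergo the same Michael addition, ring closure and sulfinate loss to give 2-amino-5-[4-(benzyloxy)benzoyl]-4-[4-(benzyloxy)-3-methoxyphenyl]-1H-pyrrole-3-carbonitrile F2. Its nitrile is hydrated (30% H2O2, K2CO3, DMSO, rt; Radziszewski reaction) to return to carboxamide 9.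

Step 3 (oxalyl chloride carbonylation). The risk is competing N-oxalylation of the amine or pyrrole nitrogen, or decomposition at 120 °C. The fallback sets out from 9 and comes back at 11 by a stepwise urethane ring closure, as used for quinazolinediones from anthranilamide. Acylation of the 2-amino group (ClCO2Et, pyridine, 0 °C → rt) gives ethyl N-{5-[4-(benzyloxy)benzoyl]-4-[4-(benzyloxy)-3-methoxyphenyl]-3-carbamoyl-1H-pyrrol-2-yl}carbamate F3. NaOEt in EtOH at reflux then drives attack of the amide nitrogen on the carbamate carbonyl, with loss of ethanol, to give 11.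

Step 4 (hydrogenolysis of 11). The risk is that the flat, strongly hydrogen-bonded deazaxanthine 11 is too insoluble, so the reaction stalls at the mono-benzyl stage and 12 cannot be purified. The fallback changes the order of events: it sets out from 9 and comes back at 12. Hydrogenolysis is run on the soluble pyrrole (H2, Pd/C, THF–MeOH, rt), where the ketone is further deactivated by push–pull conjugation with the 2-amino group. This gives 2-amino-5-(4-hydroxybenzoyl)-4-(4-hydroxy-3-methoxyphenyl)-1H-pyrrole-3-carboxamide F4, which can be chromatographed or crystallised. The pyrimidinedione ring is then closed on the unprotected compound without an acid chloride, by urea fusion (urea, 10 equiv, 180 °C melt, then dilute aqueous NaOH and acidification), giving 12 directly.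

## Further compounds

F1 | step 2 | 2-[4-(benzyloxy)-3-methoxybenzylidene]malononitrile | COc1cc(C=C(C#N)C#N)ccc1OCc1ccccc1
F2 | step 2 | 2-amino-5-[4-(benzyloxy)benzoyl]-4-[4-(benzyloxy)-3-methoxyphenyl]-1H-pyrrole-3-carbonitrile | COc1cc(-c2c(C(=O)c3ccc(OCc4ccccc4)cc3)[nH]c(N)c2C#N)ccc1OCc1ccccc1
F3 | step 3 | ethyl N-{5-[4-(benzyloxy)benzoyl]-4-[4-(benzyloxy)-3-methoxyphenyl]-3-carbamoyl-1H-pyrrol-2-yl}carbamate | CCOC(=O)Nc1[nH]c(C(=O)c2ccc(OCc3ccccc3)cc2)c(-c2ccc(OCc3ccccc3)c(OC)c2)c1C(N)=O
F4 | step 4 | 2-amino-5-(4-hydroxybenzoyl)-4-(4-hydroxy-3-methoxyphenyl)-1H-pyrrole-3-carboxamide | COc1cc(-c2c(C(=O)c3ccc(O)cc3)[nH]c(N)c2C(N)=O)ccc1O
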